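Late in the two earlier runs the readings stay level within their scatter, so I started from the end of a run.

| setting | ochre | violet | flask |
|---|---|---|---|
| substrate | 0.36 M | 0.36 M | 0.36 M |
| first nucleophile | 1.44 M | 1.44 M | 1.44 M |
| solid second nucleophile | 0.18 M | 0.72 M | 0.360 M |
| remark | run made earlier | run made earlier |  |
| time |  |  | 2.0 h |

| run | time / h | target / % | other capture product / % |
|---|---|---|---|
| ochre | 0.167 | 72 | 2 |
| ochre | 0.500 | 87 | 4 |
| ochre | 0.833 | 92 | 5 |
| ochre | 1.33 | 91 | 9 |
| ochre | 2.00 | 94 | 10 |
| ochre | 2.50 | 94 | 10 |
| violet | 0.417 | 88 | 4 |
| violet | 0.833 | 91 | 7 |
| violet | 1.33 | 92 | 4 |
| violet | 1.50 | 90 | 9 |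
| violet | 2.00 | 90 | 7 |
| violet | 2.50 | 92 | 6 |

(readings scatter by 2 percentage points)

- the numbers in the tables scatter with a standard deviation of 2 percentage points
- at the start none of the solid second nucleophile is in solution
- a reading or a percentage of target counts all its forms, free or not

* share of target in target plus other capture product at 10 s
* share of target in target plus other capture product at 5.0 min
* share of target in target plus other capture product at 2.0 h
* which of target and other capture product there is more of at 2.0 h

Does the solid make the target? The ochre run reads 94% of target, which is 0.338 M, more than the 0.18 M of solid charged, so I took the first nucleophile as its partner.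

Does more solid then give more other capture product? Over its last two readings the ochre run holds 10.0%, and the violet run, with 0.72 M of solid, holds 6.50%, less, not more, and a reading scatters by 2 percentage points. I therefore pooled those four pairs, which give target over other capture product of 11.2. Dividing by the first nucleophile charged gives 7.79 M⁻¹. This is my capture ratio, a selectivity factor: late target over late other capture product, per unit of first nucleophile charged. Both runs held 1.44 M, so its use at another charge is my assumption. With 1.44 M in the flask, the share at 2.0 h comes to 91.8%, and target leads.

How soon is that share reached? The first ochre reading, at 0.167 h, still shows 97.3%, above the late share, though its 2% of other capture product equals the scatter. I took about that value for 5.0 min, and close to 100% for 10 s, far earlier than that reading, none of the solid being in solution at the start.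

The forecast, holding that “More solid does not clearly increase the other product”, gave 99%, 97% and 92%, with target ahead.

The flask gives 99.7%, 97.1% and 92.2%, with target ahead.

    substrate → intermediate (k = 0.00950 s⁻¹)
    first nucleophile + intermediate → target (k = 0.130 M⁻¹ s⁻¹)
    second nucleophile + intermediate → other capture product (k = 0.500 M⁻¹ s⁻¹)
    solid second nucleophile ⇌ second nucleophile, rate k4*(cs4 - [second nucleophile]) while solid is left; crystals form when [second nucleophile] > cs4 (solubility = 0.0900 M, k = 0.00180 s⁻¹)
    substrate + target ⇌ idle adduct, settled at all times (K = 36.0 M⁻¹)

At 2.00 h the flask holds 92.1% of target and 7.76% of other capture product, a ratio of 11.9 against 11.2 from my capture ratio. The neighbouring flask is charged with 0.58 M of first nucleophile and ends with 0.0899 M of dissolved second nucleophile, as the flask does with 0.0899 M. There the capture ratio gives 4.52, a share of 81.9%. The neighbouring flask ends with 82.3% of target and 17.6% of other capture product, a share of 82.4%.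

The numbers in the tables were generated by integration from invented constants, noise included.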